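## Structural features

The target is a tetraflavanoid made of three fisetinidol units (T, M and E; 5-deoxyflavan-3-ols with a resorcinol-type ring A) and one (+)-catechin unit (phloroglucinol-type ring A). C4 of T is bonded to C6 of M, C4 of M to C6 of catechin, and C4 of E to C8 of catechin. Each fisetinidol unit has three contiguous stereocentres in ring C (C2, C3, C4) in the all-trans arrangement with a 4α aryl bond (T: 2R,3S,4R; M: 2R,3S,4S; E: 2R,3S,4S), and catechin adds C2 and C3 (2R,3S), eleven stereocentres in all. Seventeen hydroxyls are free (thirteen phenolic, four alcoholic); the catechol and resorcinol rings oxidise easily, free 4'-phenols allow base-induced epimerisation at C2 through a quinone methide, the benzylic C2–O1 bonds are open to hydrogenolysis, and the 4-aryl bonds, although those of 5-deoxy units tolerate dilute acid, can ionise in strong acid. The hard part is unit M: its ring A must carry unit T at C6, and its C4 must be joined, with the 4α configuration, to catechin C6, the more hindered of the two phloroglucinol positions. The key step uses the fact that ring C of unit M (O1, C2, C3, C4, C4a, C8a) lies between a resorcinol ring (C4a–C8a–O1 is a phenol with a free CH at C4a) and a three-carbon chain C4–C3–C2 with an aryl group at each end, that is, an aryl enone whose β-carbon is bonded to catechin C6. Closing ring C through C4–C4a and O1–C2 joins a T–resorcinol half to a catechin–enone half, both from the chiral pool, and leaves only C4 of M to be set by a reagent; C2 and C3 of M then follow from C4.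

## Logic of the disconnections

22 ⇒ 20 + 2. The bond between C4 of unit E and catechin C8 is cut last. In 20 that carbon is the only free position on a phloroglucinol-type ring and therefore the strongest carbon nucleophile of the molecule, while 2 ionises at C4 in dilute acid without any protecting group and is already at hand after step 1. The cut removes a whole flavan unit with three stereocentres and leaves no protecting group or halogen to be handled afterwards. The forward step needs attack on the α-face (anti to the 3-hydroxyl of 21), selectivity for C8 over the resorcinol-type rings of units T and M and of 2 itself, and conditions mild enough for seventeen free hydroxyls.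

20 ⇒ 19. Eleven benzyl–oxygen bonds and the C8–Br bond are traced back together. Bromine is needed earlier only as a blocking group, and because it is lost under the same conditions as the benzyl ethers it costs no step of its own. The forward hydrogenolysis must spare the benzylic C2–O1 bonds and the 4-aryl bonds, and the hydrogen bromide it releases must be buffered.

19 ⇒ 17. The C3–O and C2–H bonds of unit M are removed, leaving the enol ether. With C4 in place, a syn addition across C2=C3 on the face away from the C4 aryl group gives both remaining stereocentres of M at once. The forward step needs boron at C3, attack anti to the 4α-aryl group, and an organoborane that does not eliminate.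

17 ⇒ 6 + 14 (key disconnection). C4–C4a and O1–C2 of unit M are cut. This divides the molecule at its centre into two halves of similar size and reduces the stereochemical problem to one centre. The forward step needs catalyst control of the enone face. The precursors are designed for it: 6 has only its two resorcinol hydroxyls free, and 14 keeps bromine on C8 (the only other nucleophilic carbon) and benzyl groups on O5 and O7 (so that the enol ether of 17 cannot be trapped as a bicyclic ketal). The resorcinol ring of 6 has two activated free carbons, not one; the carbon between the hydroxyls is flanked on both sides, so site selectivity rests on sterics.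

14 ⇒ 11 + 12. The Cα=Cβ bond is cut. 11 cannot enolise and the E-alkene is the thermodynamic outcome, so a base-mediated condensation is sufficient.

11 ⇒ 9 ⇒ 8 ⇒ 7. The C6–CHO bond, the C8–Br bond and the five benzyl ethers are removed in turn. A formyl group enters C6 only if C8 is occupied, and bromine enters C8 selectively. Benzyl ethers survive base, acid and borane and leave in step 10.

6 ⇒ 3 + 4 (through 5). The bond between C4 of unit T and the resorcinol ring is cut. 4 is cheap enough to be used in excess, and the benzyl ethers of 3 make the product soluble and chromatographable. The forward step needs 4α selectivity and mono-alkylation at the carbon of 4 that is para to one hydroxyl and ortho to the other.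

3 ⇒ 2 ⇒ 1. The benzyl ethers and then the C4–H bond are removed. Reduction precedes benzylation because 1 is base-labile (ring contraction, C2 epimerisation, oxidation) whereas 2 is not. The C4 configuration of 2 and 3 is irrelevant because it is erased in 5 and in 21.

## Other disconnections considered

Alternative 1: The cut goes through C3–C4 of units T and M at once, with both O1–C2 bonds still open. In the forward step, bis(boronic ester) A1 would react twice with oxiranyllithium A3, made from stannane A2 by tin–lithium exchange. Each 1,2-metalate rearrangement moves a diarylmethyl group from boron to the epoxide carbon with ring opening, and oxidation of the two C–B bonds would give bis-diol A4.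
- In favour: the sequence is stereospecific (retention at the migrating carbon, inversion at the carbenoid carbon), so C2 and C3 of both units come from A2 and C4 from A1. No face of a hindered π-system has to be distinguished. Catechin C8 is open, so no blocking halogen is needed.
- Against: A1 holds two configurationally defined dibenzylic boronic esters, one flanked by two benzyloxy groups. They would need a synthesis of their own, are prone to protodeboronation, and their bulky, electron-rich groups may migrate slowly. Both homologations must succeed on one molecule. After A4, two desilylations and two ring closures with inversion at benzylic C2 remain, each with a risk of ionisation. The three stereocentres of unit T, which the chosen plan takes from 1, must be made.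
- Comparison: structurally it addresses the same region (units T and M). In principle it controls C4 of M better than the chosen plan, which relies on a catalyst there. Mechanistically it is a stoichiometric organometallic sequence at low temperature against a catalytic acid cascade. In step economy it is worse: A4 is further from the trimer than 17, and A1 is much longer to reach than 6 and 14. It is the equal of the chosen plan in leaving unit E for a late coupling and better in needing no halogen on catechin.

Alternative 2: The cut removes C2–C3 and O1–C2 in units T and M, taking each ring C back to a 2-(1-arylvinyl)phenol and an aldehyde. In the forward step, bis(vinylphenol) A5 and two equivalents of aldehyde A6 would react under a chiral phosphoric acid by Prins-type addition, ionisation and C–O closure to give bis(flav-3-ene) A7. A double hydroboration–oxidation anti to each C2 aryl group would then set C3 and C4 of both units.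
- In favour: it is the most convergent option (two rings and four bonds in one flask from a catalogue aldehyde). Unit T no longer needs 1. Catechin C8 is open. The hydroboration end game follows the same logic as the chosen plan.
- Against: two stereocentres (C2 of T and C2 of M) must be set independently by the catalyst in a C–O bond formation on a delocalised cation, so four stereoisomers are possible. A 2-aryl-2H-chromene can reopen by ionisation of its doubly activated C2–O bond or by electrocyclic ring opening, so the C2 configuration is labile. Electron-rich 1,1-diarylethylenes protonate and dimerise easily. The later hydroboration must add to an alkene with two aryl groups on C4, twice. A5 needs two methylenations at hindered diaryl ketones.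
- Comparison: structurally it creates more stereocentres by reagent control, but the chosen plan takes those of T from the chiral pool and creates only one under catalyst control. Mechanistically both are Brønsted acid cascades ending in O1–C2 closure; in the chosen plan the catalyst-controlled event is a robust C–C bond at C4, here it is the labile C2–O bond. In step economy the alternative is better at the key step (two units at once) and equal in the end game; the precursor effort is comparable.

Alternative 3: The cut removes ring A of unit E entirely (C4a–C5, C6–C7, C7–C8, C8a–C4a), which also opens ring C of E. What remains is an acyclic chain with C2, C3 and C4 already bonded to catechin C8. In the forward step, irradiation of diazo enone A8 would trigger Wolff rearrangement, intramolecular ketene–alkyne [2+2] cycloaddition, 4π ring opening, 6π closure and tautomerisation to give A9.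
- In favour: the 4→8 bond and the 4α configuration are fixed before ring A exists, so no α/β or C6/C8 question arises. Ring A is formed with its 7-hydroxyl free and correctly placed. The conditions are neutral.
- Against: it solves the easiest bond of the molecule, the one a cation coupling with a phloroglucinol ring does best, and leaves unit M untouched. A9 has C6 open, so the whole problem of attaching units T and M at that hindered carbon remains. A8 combines a diazo ketone, a Michael acceptor and an ynol ether on a chain with three contiguous stereocentres that must each be made. Photolysis next to many benzyl ethers and electron-rich rings invites carbene C–H insertion and arene cyclopropanation before the Wolff shift.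
- Comparison: structurally it concerns a different region and complements, not replaces, the chosen key step. Mechanistically it is a pericyclic cascade against an ionic annulation; it is better in regiochemical certainty and equal in the outcome at C4 of E only if the acyclic stereocontrol is complete. In step economy it is clearly worse: a long synthesis of A8 against one coupling of 20 with 2.

Key step: step 8

Remark on the chemistry: the resorcinol ring of 6 has two activated free carbons (the one para to a hydroxyl and the one between the two hydroxyls); the route relies on the steric shielding of the latter.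
Assumption on the catalyst: the (R)-configured acid is taken to be the antipode that gives the 4S configuration at C4 of unit M; if the sense of induction is the opposite, the (S)-acid is used without other change.
Assumption on supply: 12 is taken as a catalogue compound.

## Route

Step 1
Reactants: 1 (+)-fustin [(2R,3R)-2-(3,4-dihydroxyphenyl)-3,7-dihydroxychroman-4-one]
Product: 2 (+)-mollisacacidin [(2R,3S,4R)-2-(3,4-dihydroxyphenyl)chromane-3,4,7-triol; 2,3-trans-3,4-trans]
Conditions: NaBH4, MeOH, 0 °C → rt
Reagents that add atoms: none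
Why: Hydride reduction of the aryl ketone should give mainly the 3,4-trans diol, and either C4 epimer serves because this centre is erased whenever the C4 cation forms.

Step 2
Reactants: 2 (+)-mollisacacidin
Product: 3 penta-O-benzylmollisacacidin [(2R,3S,4R)-3,4,7-tris(benzyloxy)-2-[3,4-bis(benzyloxy)phenyl]chromane]
Conditions: BnBr (6.5 equiv), NaH (6.5 equiv), n-Bu4NI (cat.), DMF, 0 °C → rt
Reagents that add atoms: benzyl bromide, BrCc1ccccc1
Why: Williamson etherification of three phenols and two alcohols; the diol has no carbonyl that could enolise or ring-contract, and with BnBr present before the base the phenoxides are capped as they form, so C2 and C3 are not endangered.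

Step 3
Reactants: 3 penta-O-benzylmollisacacidin; 4 resorcinol (benzene-1,3-diol)
Product: 6 tetra-O-benzylfisetinidol-(4α→4)-resorcinol [4-{(2R,3S,4R)-3,7-bis(benzyloxy)-2-[3,4-bis(benzyloxy)phenyl]chroman-4-yl}benzene-1,3-diol], via flavan-4-yl cation 5 (not isolated)
Conditions: 4 (5 equiv), BF3·OEt2 (0.5 equiv), CH2Cl2–1,4-dioxane, −20 → 0 °C
Reagents that add atoms: none
Why: SN1 Friedel–Crafts alkylation: the Lewis acid ionises the 4-benzyloxy group to cation 5 (stabilised by O1 and the 7-benzyloxy group), which resorcinol attacks through the carbon para to one hydroxyl and ortho to the other, on the face anti to the 3-benzyloxy group, setting the 4α (3,4-trans, 4R) centre; excess 4 suppresses double alkylation.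

Step 4
Reactants: 7 (+)-catechin [(2R,3S)-2-(3,4-dihydroxyphenyl)chromane-3,5,7-triol]
Product: 8 3,5,7,3',4'-penta-O-benzyl-(+)-catechin
Conditions: BnBr (6.5 equiv), NaH (6.5 equiv), DMF, 0 °C → rt
Reagents that add atoms: benzyl bromide, BrCc1ccccc1
Why: Williamson etherification of all five hydroxyls; once the phenols are capped, base-induced C2 epimerisation through a ring B quinone methide is excluded, and C2 and C3 are untouched.

Step 5
Reactants: 8 penta-O-benzylcatechin
Product: 9 8-bromo-3,5,7,3',4'-penta-O-benzylcatechin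
Conditions: NBS (1.0 equiv), CH2Cl2, −15 → 0 °C
Reagents that add atoms: N-bromosuccinimide, O=C1CCC(=O)N1Br
Why: Electrophilic aromatic bromination; in 5,7-di-O-benzylflavans C8 is the more accessible and more reactive of the two phloroglucinol positions, so one equivalent at low temperature should give the 8-bromide, which then blocks C8 until step 10.

Step 6
Reactants: 9 8-bromo-penta-O-benzylcatechin
Product: 11 8-bromo-3,5,7,3',4'-penta-O-benzylcatechin-6-carbaldehyde, via iminium chloride 10 (not isolated)
Conditions: POCl3, DMF, ClCH2CH2Cl, 70 °C; then H2O, 60 °C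
Reagents that add atoms: N,N-dimethylformamide, CN(C)C=O; water, O
Why: Vilsmeier–Haack formylation; C6 is the only free position on the trioxygenated ring and remains activated by two ortho oxygens and one para oxygen despite the bromine; hydrolysis of iminium salt 10 releases the aldehyde.

Step 7
Reactants: 11 8-bromo-penta-O-benzylcatechin-6-carbaldehyde; 12 3',4'-bis(benzyloxy)acetophenone
Product: 14 (E)-1-[3,4-bis(benzyloxy)phenyl]-3-(8-bromo-3,5,7,3',4'-penta-O-benzylcatechin-6-yl)prop-2-en-1-one, via aldol adduct 13 (not isolated)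
Conditions: KOH (50% aq), EtOH–THF, rt
Reagents that add atoms: none
Why: Claisen–Schmidt condensation: the enolate of 12 adds to the non-enolisable aldehyde 11 and aldol 13 loses water by E1cB to the conjugated enone, whose E geometry is thermodynamic; without a free phenol, catechin C2 cannot epimerise in base.

Step 8
Reactants: 6 tetra-O-benzylfisetinidol-(4α→4)-resorcinol (1.1 equiv); 14 (E)-enone
Product: 17 flav-2-ene trimer [(4S)-2-[3,4-bis(benzyloxy)phenyl]-4-(8-bromo-penta-O-benzylcatechin-6-yl)-6-(tetra-O-benzylfisetinidol-4α-yl)-4H-chromen-7-ol], via Michael adduct ketone 15 (not isolated), via 2-hydroxyflavan hemiketal 16 (not isolated)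
Conditions: (R)-3,3'-bis(2,4,6-triisopropylphenyl)-BINOL N-triflylphosphoramide (10 mol %), 5 Å MS, CH2Cl2, 0 °C → rt; filtration through Et3N-deactivated silica, used at once
Reagents that add atoms: none
Why: The strong chiral acid activates the carbonyl of 14 by hydrogen bonding and binds a hydroxyl of 6 through its phosphoryl oxygen, so that the unhindered activated carbon of the resorcinol ring (para to one hydroxyl, ortho to the other) adds to the enone β-carbon in a Friedel–Crafts conjugate addition, forming C4–C4a and giving ketone 15 after rearomatisation. The ortho hydroxyl then adds to the ketone (6-exo-trig hemiketalisation, forming O1–C2) to give 16, and acid-induced loss of water through the 2-aryl oxocarbenium ion and loss of H-3 gives the enol ether 17, so ring C of unit M closes by O-attack on a carbonyl followed by dehydration. The closest known reaction type is the acid-catalysed condensation of activated phenols and naphthols with chalcones to 2,4-diaryl-4H-chromenes, including its chiral phosphoric acid variants. The one new stereocentre, C4 of unit M (4S, aryl α), is created in the C–C bond-forming event and is set by the chiral pocket of the catalyst, because the stereocentres of unit T and of catechin are too remote to bias the enone faces. The step needs C- over O-alkylation, 1,4- over 1,2-addition, one site on the resorcinol ring and no further reaction of 17. The substrates secure this: the soft para-activated carbon of a free resorcinol prefers the β-carbon, the carbon between the two hydroxyls is flanked on both sides, bromine on catechin C8 removes the only other nucleophilic carbon of 14, and the benzyl ethers on O5 and O7 of catechin prevent ketal formation at C2 of 17.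

Step 9
Reactants: 17 flav-2-ene trimer
Product: 19 tetra-O-benzylfisetinidol-(4α→6)-3',4'-di-O-benzylfisetinidol-(4α→6)-8-bromo-penta-O-benzylcatechin [unit M 2R,3S,4S; its 3-OH and 7-OH free], via C3 alkylborane 18 (not isolated)
Conditions: BH3·SMe2 (4 equiv), THF, 0 °C → rt; then 2 M NaOH, 30% H2O2, 0 °C
Reagents that add atoms: hydrogen peroxide, OO
Why: Hydroboration–oxidation of a cyclic enol ether: boron adds to C3 (β to O1, less substituted) and hydrogen to C2, syn, on the β-face away from the bulky 4α-aryl group, and oxidation with retention gives the 3β-hydroxyl and 2β-hydrogen, i.e. the 2,3-trans-3,4-trans (2R,3S) arrangement; excess borane covers the hydride consumed by the phenol.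

Step 10
Reactants: 19 bromo trimer
Product: 20 fisetinidol-(4α→6)-fisetinidol-(4α→6)-catechin (free trimer, C8–H)
Conditions: H2 (1 atm), Pd(OH)2/C, NaOAc (1.5 equiv), THF–MeOH–H2O, rt; filtration under Ar
Reagents that add atoms: none
Why: Catalytic hydrogenolysis cleaves the eleven benzyl ethers and hydrodehalogenates the C8–Br bond in one operation, with NaOAc taking up the hydrogen bromide; the ring C2–O1 bonds and the 4-aryl bonds should survive if the reaction is stopped at complete debenzylation, and no stereocentre is touched.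

Step 11
Reactants: 20 free trimer; 2 (+)-mollisacacidin (1.3 equiv, added in portions)
Product: 22 CNP0263622.1 [fisetinidol-(4α→6)-fisetinidol-(4α→6)-catechin carrying a second fisetinidol-(4α→8) unit on catechin], via free flavan-4-yl cation 21 (not isolated)
Conditions: 0.1 M aq HCl, rt, under Ar; EtOAc extraction; Sephadex LH-20 (EtOH)
Reagents that add atoms: none
Why: Acid-catalysed flavan-3,4-diol condensation (SN1 Friedel–Crafts): the benzylic 4-hydroxyl of 2 ionises to cation 21, stabilised as a para-quinone methide by the 7-hydroxyl and by O1, and catechin C8, the only free carbon on a phloroglucinol-type ring, attacks it on the face anti to the 3-hydroxyl to give the 4α (3,4-trans, 4S) bond. The resorcinol-type rings of units T and M and of 2 itself are much weaker nucleophiles, and the 5-deoxy interflavanyl bonds already present should not ionise in acid of this strength.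

## Compound list

1 | (+)-fustin, (2R,3R)-2-(3,4-dihydroxyphenyl)-3,7-dihydroxychroman-4-one | Oc1ccc2c(c1)O[C@H](c1ccc(O)c(O)c1)[C@@H](O)C2=O | starting material
2 | (+)-mollisacacidin, (2R,3S,4R)-2-(3,4-dihydroxyphenyl)chromane-3,4,7-triol | Oc1ccc2c(c1)O[C@H](c1ccc(O)c(O)c1)[C@@H](O)[C@@H]2O | intermediate
3 | penta-O-benzylmollisacacidin, (2R,3S,4R)-3,4,7-tris(benzyloxy)-2-[3,4-bis(benzyloxy)phenyl]chromane | c9ccccc9COc1ccc2c(c1)O[C@H](c1ccc(OCc9ccccc9)c(OCc9ccccc9)c1)[C@@H](OCc9ccccc9)[C@@H]2OCc9ccccc9 | intermediate
4 | resorcinol | Oc1cccc(O)c1 | starting material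
5 | (2R,3S)-3,7-bis(benzyloxy)-2-[3,4-bis(benzyloxy)phenyl]chroman-4-ylium (benzylated flavan-4-yl cation) | c9ccccc9COc1ccc2c(c1)O[C@H](c1ccc(OCc9ccccc9)c(OCc9ccccc9)c1)[C@@H](OCc9ccccc9)[CH+]2 | intermediate (not isolated)
6 | tetra-O-benzylfisetinidol-(4α→4)-resorcinol, 4-{(2R,3S,4R)-3,7-bis(benzyloxy)-2-[3,4-bis(benzyloxy)phenyl]chroman-4-yl}benzene-1,3-diol | c9ccccc9COc1ccc2c(c1)O[C@H](c1ccc(OCc9ccccc9)c(OCc9ccccc9)c1)[C@@H](OCc9ccccc9)[C@@H]2c1ccc(O)cc1O | intermediate
7 | (+)-catechin, (2R,3S) | Oc1cc(O)c2c(c1)O[C@H](c1ccc(O)c(O)c1)[C@@H](O)C2 | starting material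
8 | 3,5,7,3',4'-penta-O-benzyl-(+)-catechin | c9ccccc9COc1cc(OCc9ccccc9)c2c(c1)O[C@H](c1ccc(OCc9ccccc9)c(OCc9ccccc9)c1)[C@@H](OCc9ccccc9)C2 | intermediate
9 | 8-bromo-3,5,7,3',4'-penta-O-benzylcatechin | c9ccccc9COc1cc(OCc9ccccc9)c2c(c1Br)O[C@H](c1ccc(OCc9ccccc9)c(OCc9ccccc9)c1)[C@@H](OCc9ccccc9)C2 | intermediate
10 | N-[(8-bromo-penta-O-benzylcatechin-6-yl)methylidene]-N-methylmethanaminium chloride | C[N+](C)=Cc1c(OCc9ccccc9)c2c(c(Br)c1OCc9ccccc9)O[C@H](c1ccc(OCc9ccccc9)c(OCc9ccccc9)c1)[C@@H](OCc9ccccc9)C2.[Cl-] | intermediate (not isolated)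
11 | 8-bromo-3,5,7,3',4'-penta-O-benzylcatechin-6-carbaldehyde | O=Cc1c(OCc9ccccc9)c2c(c(Br)c1OCc9ccccc9)O[C@H](c1ccc(OCc9ccccc9)c(OCc9ccccc9)c1)[C@@H](OCc9ccccc9)C2 | intermediate
12 | 3',4'-bis(benzyloxy)acetophenone | CC(=O)c1ccc(OCc9ccccc9)c(OCc9ccccc9)c1 | starting material
13 | 1-[3,4-bis(benzyloxy)phenyl]-3-hydroxy-3-(8-bromo-penta-O-benzylcatechin-6-yl)propan-1-one (carbinol centre undefined) | O=C(CC(O)c1c(OCc9ccccc9)c2c(c(Br)c1OCc9ccccc9)O[C@H](c1ccc(OCc9ccccc9)c(OCc9ccccc9)c1)[C@@H](OCc9ccccc9)C2)c1ccc(OCc9ccccc9)c(OCc9ccccc9)c1 | intermediate (not isolated)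
14 | (E)-1-[3,4-bis(benzyloxy)phenyl]-3-(8-bromo-penta-O-benzylcatechin-6-yl)prop-2-en-1-one | O=C(/C=C/c1c(OCc9ccccc9)c2c(c(Br)c1OCc9ccccc9)O[C@H](c1ccc(OCc9ccccc9)c(OCc9ccccc9)c1)[C@@H](OCc9ccccc9)C2)c1ccc(OCc9ccccc9)c(OCc9ccccc9)c1 | intermediate
15 | (3S)-1-[3,4-bis(benzyloxy)phenyl]-3-(8-bromo-penta-O-benzylcatechin-6-yl)-3-[2,4-dihydroxy-5-(tetra-O-benzylfisetinidol-4α-yl)phenyl]propan-1-one | c9ccccc9COc1ccc2c(c1)O[C@H](c1ccc(OCc9ccccc9)c(OCc9ccccc9)c1)[C@@H](OCc9ccccc9)[C@@H]2c1cc([C@H](CC(=O)c2ccc(OCc9ccccc9)c(OCc9ccccc9)c2)c2c(OCc9ccccc9)c3c(c(Br)c2OCc9ccccc9)O[C@H](c2ccc(OCc9ccccc9)c(OCc9ccccc9)c2)[C@@H](OCc9ccccc9)C3)c(O)cc1O | intermediate (not isolated)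
16 | 2-hydroxyflavan hemiketal of 15 (ring C of unit M closed, C2 undefined, 4S) | c9ccccc9COc1ccc2c(c1)O[C@H](c1ccc(OCc9ccccc9)c(OCc9ccccc9)c1)[C@@H](OCc9ccccc9)[C@@H]2c1cc2c(cc1O)OC(O)(c1ccc(OCc9ccccc9)c(OCc9ccccc9)c1)C[C@@H]2c1c(OCc9ccccc9)c2c(c(Br)c1OCc9ccccc9)O[C@H](c1ccc(OCc9ccccc9)c(OCc9ccccc9)c1)[C@@H](OCc9ccccc9)C2 | intermediate (not isolated)
17 | flav-2-ene trimer, (4S)-2-[3,4-bis(benzyloxy)phenyl]-4-(8-bromo-penta-O-benzylcatechin-6-yl)-6-(tetra-O-benzylfisetinidol-4α-yl)-4H-chromen-7-ol | c9ccccc9COc1ccc2c(c1)O[C@H](c1ccc(OCc9ccccc9)c(OCc9ccccc9)c1)[C@@H](OCc9ccccc9)[C@@H]2c1cc2c(cc1O)OC(c1ccc(OCc9ccccc9)c(OCc9ccccc9)c1)=C[C@@H]2c1c(OCc9ccccc9)c2c(c(Br)c1OCc9ccccc9)O[C@H](c1ccc(OCc9ccccc9)c(OCc9ccccc9)c1)[C@@H](OCc9ccccc9)C2 | intermediate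
18 | C3 alkylborane of 17 (boron 3β, hydrogen 2β; drawn as the monoalkylborane) | c9ccccc9COc1ccc2c(c1)O[C@H](c1ccc(OCc9ccccc9)c(OCc9ccccc9)c1)[C@@H](OCc9ccccc9)[C@@H]2c1cc2c(cc1O)O[C@H](c1ccc(OCc9ccccc9)c(OCc9ccccc9)c1)[C@@H](B)[C@@H]2c1c(OCc9ccccc9)c2c(c(Br)c1OCc9ccccc9)O[C@H](c1ccc(OCc9ccccc9)c(OCc9ccccc9)c1)[C@@H](OCc9ccccc9)C2 | intermediate (not isolated)
19 | tetra-O-benzylfisetinidol-(4α→6)-3',4'-di-O-benzylfisetinidol-(4α→6)-8-bromo-penta-O-benzylcatechin (unit M 2R,3S,4S) | c9ccccc9COc1ccc2c(c1)O[C@H](c1ccc(OCc9ccccc9)c(OCc9ccccc9)c1)[C@@H](OCc9ccccc9)[C@@H]2c1cc2c(cc1O)O[C@H](c1ccc(OCc9ccccc9)c(OCc9ccccc9)c1)[C@@H](O)[C@@H]2c1c(OCc9ccccc9)c2c(c(Br)c1OCc9ccccc9)O[C@H](c1ccc(OCc9ccccc9)c(OCc9ccccc9)c1)[C@@H](OCc9ccccc9)C2 | intermediate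
20 | fisetinidol-(4α→6)-fisetinidol-(4α→6)-catechin (free trimer) | Oc1ccc2c(c1)O[C@H](c1ccc(O)c(O)c1)[C@@H](O)[C@@H]2c1cc2c(cc1O)O[C@H](c1ccc(O)c(O)c1)[C@@H](O)[C@@H]2c1c(O)c2c(cc1O)O[C@H](c1ccc(O)c(O)c1)[C@@H](O)C2 | intermediate
21 | (2R,3S)-2-(3,4-dihydroxyphenyl)-3,7-dihydroxychroman-4-ylium (free flavan-4-yl cation) | Oc1ccc2c(c1)O[C@H](c1ccc(O)c(O)c1)[C@@H](O)[CH+]2 | intermediate (not isolated)
22 | CNP0263622.1, fisetinidol-(4α→6)-fisetinidol-(4α→6)-catechin-(8←4α)-fisetinidol | Oc1ccc2c(c1)O[C@H](c1ccc(O)c(O)c1)[C@@H](O)[C@@H]2c1cc2c(cc1O)O[C@H](c1ccc(O)c(O)c1)[C@@H](O)[C@@H]2c1c(O)c2c(c([C@@H]3c4ccc(O)cc4O[C@H](c4ccc(O)c(O)c4)[C@H]3O)c1O)O[C@H](c1ccc(O)c(O)c1)[C@@H](O)C2 | target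

## Step count and least certain steps

Total step count: 11. Longest linear sequence: 8 steps (steps 4 to 11, from 7 to 22).

Step 8 (key step). The most likely failures are a sluggish conjugate addition and insufficient facial discrimination. The β-carbon of 14 is shielded by two ortho benzyloxy groups and deactivated by the donor ring, and the catalyst has to work against that bulk. Acid-induced reversal of the C4–aryl bond could also erode the configuration. The fallback separates C–C bond formation from ring closure and moves stereocontrol to a metal–ligand complex.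
- It sets out from 6. Bromination (NBS, 1 equiv, CH2Cl2–THF, −78 °C) at the free carbon para to a hydroxyl should give 4-bromo-6-(tetra-O-benzylfisetinidol-4α-yl)benzene-1,3-diol F1, the free-phenol ring being brominated in preference to the ether rings.
- MOMCl and i-Pr2NEt convert it into the bis(methoxymethyl) ether F2.
- Miyaura borylation (PdCl2(dppf), B2pin2, KOAc, dioxane, 80 °C) gives the pinacol boronate F3.
- Rhodium-catalysed asymmetric 1,4-addition to 14 (Rh(acac)(C2H4)2, (S)- or (R)-BINAP, aq KOH, dioxane, 60 °C) gives the bis(methoxymethyl) ether of the β,β-diaryl ketone F4, with C4 set by the ligand.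
- Aqueous HCl in THF removes the two acetals to give 15, which is closed and dehydrated with a mild achiral acid (PPTS, toluene, 4 Å MS). The fallback comes back to the route at 17.

Step 11. The most likely failures are incomplete facial selectivity (attack syn to the 3-hydroxyl, giving the 4β epimer), competing substitution on the resorcinol-type rings or self-condensation of 2, and oxidative loss of the polyphenols during the acid treatment, all of which make the final purification harder. The fallback moves the coupling to protected material under low-temperature kinetic control.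
- It sets out from 19. Bromine–lithium exchange (n-BuLi, 3.5 equiv, THF, −78 °C) gives the trilithio species F5 (lithium on catechin C8, lithium phenoxide and alkoxide on unit M).
- Quenching with MeOH gives the debrominated protected trimer F6.
- F6 is coupled with 3 (TMSOTf, 0.3 equiv, 4 Å MS, CH2Cl2, −78 → −30 °C), which ionises to cation 5; attack of catechin C8 anti to the 3-benzyloxy group should give the pentadeca-O-benzyl tetraflavanoid F7, which can be chromatographed on silica.
- Hydrogenolysis (H2, Pd(OH)2/C, THF–MeOH–H2O) then removes the fifteen benzyl groups. The fallback comes back to the route at 22.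

Step 9. The most likely failures are β-elimination of the β-aryloxy organoborane 18 with opening of ring C, incomplete facial selectivity, and acid- or air-induced decay of 17 before it reacts. The fallback replaces hydroboration by dihydroxylation and ionic reduction.
- It sets out from 17. OsO4 (cat.) and NMO in acetone–H2O should add to the β-face, anti to the 4α-aryl group, to give the 2β,3β-dihydroxy hemiketal F8.
- Et3SiH and BF3·OEt2 in CH2Cl2 at −78 °C ionise the hemiketal to the 2-aryl oxocarbenium ion F9 and reduce it; axial hydride delivery places the aryl group equatorial (2,3-trans). The fallback comes back to the route at 19.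

Step 6. The most likely failure is slow substitution at a carbon flanked by two benzyloxy groups, which gives time for debenzylation or ipso attack at the brominated carbon. The fallback replaces electrophilic formylation by halogen–metal exchange.
- It sets out from 9. Iodination (NIS, cat. TFA, CH2Cl2–MeCN, 0 °C) gives 8-bromo-6-iodo-penta-O-benzylcatechin F10.
- Iodine–magnesium exchange with i-PrMgCl·LiCl (THF, −40 °C) is much faster than bromine–magnesium exchange and gives the C6 arylmagnesium chloride F11.
- Quenching with DMF and aqueous work-up give the aldehyde. The fallback comes back to the route at 11.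

## Further compounds

F1 | step 8 | 4-bromo-6-(tetra-O-benzylfisetinidol-4α-yl)benzene-1,3-diol | c9ccccc9COc1ccc2c(c1)O[C@H](c1ccc(OCc9ccccc9)c(OCc9ccccc9)c1)[C@@H](OCc9ccccc9)[C@@H]2c1cc(Br)c(O)cc1O
F2 | step 8 | bis(methoxymethyl) ether of F1 | c9ccccc9COc1ccc2c(c1)O[C@H](c1ccc(OCc9ccccc9)c(OCc9ccccc9)c1)[C@@H](OCc9ccccc9)[C@@H]2c1cc(Br)c(OCOC)cc1OCOC
F3 | step 8 | pinacol boronate from F2 | c9ccccc9COc1ccc2c(c1)O[C@H](c1ccc(OCc9ccccc9)c(OCc9ccccc9)c1)[C@@H](OCc9ccccc9)[C@@H]2c1cc(B3OC(C)(C)C(C)(C)O3)c(OCOC)cc1OCOC
F4 | step 8 | bis(methoxymethyl) ether of ketone 15 | c9ccccc9COc1ccc2c(c1)O[C@H](c1ccc(OCc9ccccc9)c(OCc9ccccc9)c1)[C@@H](OCc9ccccc9)[C@@H]2c1cc([C@H](CC(=O)c2ccc(OCc9ccccc9)c(OCc9ccccc9)c2)c2c(OCc9ccccc9)c3c(c(Br)c2OCc9ccccc9)O[C@H](c2ccc(OCc9ccccc9)c(OCc9ccccc9)c2)[C@@H](OCc9ccccc9)C3)c(OCOC)cc1OCOC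
F5 | step 11 | trilithio derivative of 19 (lithium on catechin C8, lithium phenoxide and alkoxide on unit M) | c9ccccc9COc1ccc2c(c1)O[C@H](c1ccc(OCc9ccccc9)c(OCc9ccccc9)c1)[C@@H](OCc9ccccc9)[C@@H]2c1cc2c(cc1O[Li])O[C@H](c1ccc(OCc9ccccc9)c(OCc9ccccc9)c1)[C@@H](O[Li])[C@@H]2c1c(OCc9ccccc9)c2c(c([Li])c1OCc9ccccc9)O[C@H](c1ccc(OCc9ccccc9)c(OCc9ccccc9)c1)[C@@H](OCc9ccccc9)C2
F6 | step 11 | tetra-O-benzylfisetinidol-(4α→6)-3',4'-di-O-benzylfisetinidol-(4α→6)-penta-O-benzylcatechin (C8–H) | c9ccccc9COc1ccc2c(c1)O[C@H](c1ccc(OCc9ccccc9)c(OCc9ccccc9)c1)[C@@H](OCc9ccccc9)[C@@H]2c1cc2c(cc1O)O[C@H](c1ccc(OCc9ccccc9)c(OCc9ccccc9)c1)[C@@H](O)[C@@H]2c1c(OCc9ccccc9)c2c(cc1OCc9ccccc9)O[C@H](c1ccc(OCc9ccccc9)c(OCc9ccccc9)c1)[C@@H](OCc9ccccc9)C2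
F7 | step 11 | pentadeca-O-benzyl tetraflavanoid (F6 with a tetra-O-benzylfisetinidol-4α-yl group on catechin C8; unit E 2R,3S,4S) | c9ccccc9COc1ccc2c(c1)O[C@H](c1ccc(OCc9ccccc9)c(OCc9ccccc9)c1)[C@@H](OCc9ccccc9)[C@@H]2c1cc2c(cc1O)O[C@H](c1ccc(OCc9ccccc9)c(OCc9ccccc9)c1)[C@@H](O)[C@@H]2c1c(OCc9ccccc9)c2c(c([C@@H]3c4ccc(OCc9ccccc9)cc4O[C@H](c4ccc(OCc9ccccc9)c(OCc9ccccc9)c4)[C@H]3OCc9ccccc9)c1OCc9ccccc9)O[C@H](c1ccc(OCc9ccccc9)c(OCc9ccccc9)c1)[C@@H](OCc9ccccc9)C2
F8 | step 9 | 2β,3β-dihydroxy hemiketal from 17 (2-hydroxyflavan-3-ol in unit M) | c9ccccc9COc1ccc2c(c1)O[C@H](c1ccc(OCc9ccccc9)c(OCc9ccccc9)c1)[C@@H](OCc9ccccc9)[C@@H]2c1cc2c(cc1O)O[C@](O)(c1ccc(OCc9ccccc9)c(OCc9ccccc9)c1)[C@@H](O)[C@@H]2c1c(OCc9ccccc9)c2c(c(Br)c1OCc9ccccc9)O[C@H](c1ccc(OCc9ccccc9)c(OCc9ccccc9)c1)[C@@H](OCc9ccccc9)C2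
F9 | step 9 | 2-aryl oxocarbenium ion from F8 (unit M, 3β-hydroxyl retained) | c9ccccc9COc1ccc2c(c1)O[C@H](c1ccc(OCc9ccccc9)c(OCc9ccccc9)c1)[C@@H](OCc9ccccc9)[C@@H]2c1cc2c(cc1O)[O+]=C(c1ccc(OCc9ccccc9)c(OCc9ccccc9)c1)[C@@H](O)[C@@H]2c1c(OCc9ccccc9)c2c(c(Br)c1OCc9ccccc9)O[C@H](c1ccc(OCc9ccccc9)c(OCc9ccccc9)c1)[C@@H](OCc9ccccc9)C2
F10 | step 6 | 8-bromo-6-iodo-3,5,7,3',4'-penta-O-benzylcatechin | Ic1c(OCc9ccccc9)c2c(c(Br)c1OCc9ccccc9)O[C@H](c1ccc(OCc9ccccc9)c(OCc9ccccc9)c1)[C@@H](OCc9ccccc9)C2
F11 | step 6 | (8-bromo-penta-O-benzylcatechin-6-yl)magnesium chloride | Cl[Mg]c1c(OCc9ccccc9)c2c(c(Br)c1OCc9ccccc9)O[C@H](c1ccc(OCc9ccccc9)c(OCc9ccccc9)c1)[C@@H](OCc9ccccc9)C2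
A1 | alternative 1 | bis(pinacol boronic ester) with boron on the future C4 of units T and M | c9ccccc9COc1ccc(c(O[Si](C)(C)C(C)(C)C)c1)[C@H](B4OC(C)(C)C(C)(C)O4)c1cc([C@H](B4OC(C)(C)C(C)(C)O4)c2c(OCc9ccccc9)c3c(cc2OCc9ccccc9)O[C@H](c2ccc(OCc9ccccc9)c(OCc9ccccc9)c2)[C@@H](OCc9ccccc9)C3)c(O[Si](C)(C)C(C)(C)C)cc1OCc9ccccc9
A2 | alternative 1 | trans-2-[3,4-bis(benzyloxy)phenyl]-3-(tributylstannyl)oxirane | CCCC[Sn](CCCC)(CCCC)[C@@H]1O[C@H]1c1ccc(OCc9ccccc9)c(OCc9ccccc9)c1
A3 | alternative 1 | trans-3-[3,4-bis(benzyloxy)phenyl]oxiranyllithium | [Li][C@@H]1O[C@H]1c1ccc(OCc9ccccc9)c(OCc9ccccc9)c1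
A4 | alternative 1 | open-chain bis(1,1,3-triarylpropane-2,3-diol) on penta-O-benzylcatechin | c9ccccc9COc1ccc(c(O[Si](C)(C)C(C)(C)C)c1)[C@H]([C@H](O)[C@@H](O)c1ccc(OCc9ccccc9)c(OCc9ccccc9)c1)c1cc([C@H]([C@H](O)[C@@H](O)c2ccc(OCc9ccccc9)c(OCc9ccccc9)c2)c2c(OCc9ccccc9)c3c(cc2OCc9ccccc9)O[C@H](c2ccc(OCc9ccccc9)c(OCc9ccccc9)c2)[C@@H](OCc9ccccc9)C3)c(O[Si](C)(C)C(C)(C)C)cc1OCc9ccccc9
A5 | alternative 2 | bis[2-(1-arylvinyl)phenol] on penta-O-benzylcatechin C6 | c9ccccc9COc1ccc(C(=C)c2cc(C(=C)c3c(OCc9ccccc9)c4c(cc3OCc9ccccc9)O[C@H](c3ccc(OCc9ccccc9)c(OCc9ccccc9)c3)[C@@H](OCc9ccccc9)C4)c(O)cc2OCc9ccccc9)c(O)c1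
A6 | alternative 2 | 3,4-bis(benzyloxy)benzaldehyde | O=Cc1ccc(OCc9ccccc9)c(OCc9ccccc9)c1
A7 | alternative 2 | benzylated T–M–catechin trimer with C3=C4 double bonds in units T and M | c9ccccc9COc1ccc2c(c1)O[C@H](c1ccc(OCc9ccccc9)c(OCc9ccccc9)c1)C=C2c1cc2c(cc1OCc9ccccc9)O[C@H](c1ccc(OCc9ccccc9)c(OCc9ccccc9)c1)C=C2c1c(OCc9ccccc9)c2c(cc1OCc9ccccc9)O[C@H](c1ccc(OCc9ccccc9)c(OCc9ccccc9)c1)[C@@H](OCc9ccccc9)C2
A8 | alternative 3 | α-diazo vinyl ketone with tethered ethynyl ether on C8 of penta-O-benzylcatechin | c1c(OCc9ccccc9)c2c(c([C@H](C(=[N+]=[N-])C(=O)C=C)[C@H](OCc9ccccc9)[C@@H](c3ccc(OCc9ccccc9)c(OCc9ccccc9)c3)OC#C)c1OCc9ccccc9)O[C@H](c1ccc(OCc9ccccc9)c(OCc9ccccc9)c1)[C@@H](OCc9ccccc9)C2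
A9 | alternative 3 | benzylated fisetinidol-(4α→8)-catechin with free 7-hydroxyl on unit E and open catechin C6 | c1c(OCc9ccccc9)c2c(c([C@@H]3c4ccc(O)cc4O[C@H](c4ccc(OCc9ccccc9)c(OCc9ccccc9)c4)[C@H]3OCc9ccccc9)c1OCc9ccccc9)O[C@H](c1ccc(OCc9ccccc9)c(OCc9ccccc9)c1)[C@@H](OCc9ccccc9)C2
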